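**Strategy.** The oxolane (O1, C2, C3 bearing the carbinol arm, C4 bearing the benzyl group, C5) hides a γ-hydroxy 1,4-dicarbonyl: C5 is the carbonyl carbon of a 3-arylpropanal and C3 the α-carbon of an aryl ketone. The key step couples aldehyde 6 with α-bromo-β-hydroxy ketone 4 by enantioselective photoredox organocatalytic α-alkylation; the C3–C4 bond forms by radical addition to a chiral enamine and the pendant hydroxyl at once closes O1–C5 as a lactol. Both partners derive from one benzaldehyde. Lactol deoxygenation, epimerisation to the trans ring, a matched CBS reduction and hydrogenolysis complete the synthesis.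

Key step: step 6

Remark: both phenols are carried as benzyl ethers from commercial 1 (otherwise one benzylation from syringaldehyde), because free 4-hydroxy-3,5-dimethoxyphenyl groups would not tolerate the oxidant of step 2 or the photoredox conditions of step 6.

Step 1
Reactants: 1 4-(benzyloxy)-3,5-dimethoxybenzaldehyde
Product: 2 rac-1-[4-(benzyloxy)-3,5-dimethoxyphenyl]prop-2-en-1-ol
Conditions: vinylMgBr (1.2 equiv), THF, 0 °C; aqueous work-up
Reagents that add atoms: vinylmagnesium bromide, C=C[Mg]Br
Why: Grignard 1,2-addition to the aryl aldehyde should give the allylic alcohol as a racemate, whose stereocentre is removed in step 2.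

Step 2
Reactants: 2 rac-1-[4-(benzyloxy)-3,5-dimethoxyphenyl]prop-2-en-1-ol
Product: 3 1-[4-(benzyloxy)-3,5-dimethoxyphenyl]prop-2-en-1-one
Conditions: Dess–Martin periodinane (1.2 equiv), CH2Cl2, 0 °C to rt
Reagents that add atoms: none
Why: Dess–Martin oxidation of the benzylic and allylic secondary alcohol should give the aryl vinyl ketone without touching the benzyl ether, and no stereocentre remains.

Step 3
Reactants: 3 1-[4-(benzyloxy)-3,5-dimethoxyphenyl]prop-2-en-1-one
Product: 4 rac-1-[4-(benzyloxy)-3,5-dimethoxyphenyl]-2-bromo-3-hydroxypropan-1-one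
Conditions: NBS (1.05 equiv), acetone/H2O, 0 °C to rt, dark
Reagents that add atoms: N-bromosuccinimide, O=C1CCC(=O)N1Br; water, O
Why: Bromohydrin formation (cohalogenation) should open the bromonium ion with water at the terminal carbon remote from the carbonyl group, so that bromine ends α and hydroxyl β to the ketone; the racemic centre is erased at the radical stage of step 6.

Step 4
Reactants: 1 4-(benzyloxy)-3,5-dimethoxybenzaldehyde
Product: 5 (E)-3-[4-(benzyloxy)-3,5-dimethoxyphenyl]prop-2-enal
Conditions: Ph3P=CHCHO (1.1 equiv), toluene, 80 °C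
Reagents that add atoms: (triphenylphosphoranylidene)acetaldehyde, O=CC=P(c1ccccc1)(c1ccccc1)c1ccccc1
Why: Wittig olefination with the stabilised formyl ylide should give the (E)-enal selectively.

Step 5
Reactants: 5 (E)-3-[4-(benzyloxy)-3,5-dimethoxyphenyl]prop-2-enal
Product: 6 3-[4-(benzyloxy)-3,5-dimethoxyphenyl]propanal
Conditions: Hantzsch ester (diethyl 2,6-dimethyl-1,4-dihydropyridine-3,5-dicarboxylate, 1.1 equiv), (PhCH2)2NH2+ CF3CO2− (5 mol %), THF, rt
Reagents that add atoms: none
Why: Iminium-catalysed transfer hydrogenation with a Hantzsch ester (organocatalytic conjugate reduction) should reduce only the C=C bond and leave the aldehyde and the benzyl ether intact.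

Step 6
Reactants: 6 3-[4-(benzyloxy)-3,5-dimethoxyphenyl]propanal (1.5 equiv); 4 rac-1-[4-(benzyloxy)-3,5-dimethoxyphenyl]-2-bromo-3-hydroxypropan-1-one
Product: 8 (3R)-4-[4-(benzyloxy)-3,5-dimethoxybenzoyl]-3-[4-(benzyloxy)-3,5-dimethoxybenzyl]oxolan-2-ol (lactol; epimers at C2/C4), via γ-hydroxy aldehyde 7 (not isolated)
Conditions: Ru(bpy)3Cl2 (0.5 mol %), (2R,5S)-2-tert-butyl-3,5-dimethylimidazolidin-4-one·CF3SO3H (20 mol %), 2,6-lutidine (2 equiv), DMF, blue LEDs, 23 °C
Reagents that add atoms: none
Why: Aldehyde 6 condenses with the imidazolidinone to an (E)-enamine while Ru(bpy)3+ (monovalent ruthenium, formed from the photoexcited divalent ruthenium complex) cleaves the C–Br bond of 4 to an electrophilic α-acyl radical; this adds to the enamine, the α-amino radical is oxidised by photoexcited Ru(bpy)3(2+) to the iminium ion, and hydrolysis releases γ-hydroxy aldehyde 7, in which the bond between the two future substituted ring carbons is made. The closest known reaction type is the enantioselective photoredox organocatalytic α-alkylation of aldehydes with α-bromo carbonyl compounds, here followed by ring–chain tautomerism. The ring closes by 5-exo-trig addition of the γ-hydroxyl to the aldehyde carbon, which makes the O–C bond of lactol 8 (the later ring O–CH2 bond beside the benzyl-bearing carbon). The benzyl-bearing centre is set by the catalyst, since the enamine lies away from the tert-butyl group, the 5-methyl group shields its Re face and Si-face attack gives R; the aroyl-bearing and anomeric centres form as mixtures, the first being corrected in step 8 and the second removed in step 7. The step needs radical addition to the enamine to outrun reduction of the radical, which the polarity match of an electron-poor radical and an electron-rich enamine should secure, and the regiochemistry is fixed because bromine marks the only radical site and only a five-membered lactol can form. The α-branched product is masked as the lactol, so the new centre should not racemise by renewed enamine formation.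

Step 7
Reactants: 8 (3R)-4-[4-(benzyloxy)-3,5-dimethoxybenzoyl]-3-[4-(benzyloxy)-3,5-dimethoxybenzyl]oxolan-2-ol
Product: 9 [4-(benzyloxy)-3,5-dimethoxyphenyl]{(4R)-4-[4-(benzyloxy)-3,5-dimethoxybenzyl]oxolan-3-yl}methanone (epimers at oxolane C3)
Conditions: Et3SiH (3 equiv), BF3·OEt2 (1.5 equiv, Lewis acid promoter), CH2Cl2, −78 to −40 °C
Reagents that add atoms: none
Why: Ionic hydrogenation of the lactol (cyclic oxocarbenium ion, then hydride from Et3SiH) should remove the anomeric hydroxyl at low temperature faster than the aryl ketone reacts, and the catalyst-set centre is not affected.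

Step 8
Reactants: 9 [4-(benzyloxy)-3,5-dimethoxyphenyl]{(4R)-4-[4-(benzyloxy)-3,5-dimethoxybenzyl]oxolan-3-yl}methanone (epimers at oxolane C3)
Product: 10 [4-(benzyloxy)-3,5-dimethoxyphenyl]{(3R,4R)-4-[4-(benzyloxy)-3,5-dimethoxybenzyl]oxolan-3-yl}methanone (trans)
Conditions: NaOMe (0.2 equiv), MeOH/THF, rt
Reagents that add atoms: none
Why: Base-mediated epimerisation through the ketone enolate should funnel the mixture to the thermodynamically favoured trans-3,4-disubstituted oxolane, because the benzyl-bearing centre has no acidic hydrogen and ring opening by β-elimination would be a disfavoured reverse 5-endo-trig process.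

Step 9
Reactants: 10 [4-(benzyloxy)-3,5-dimethoxyphenyl]{(3R,4R)-4-[4-(benzyloxy)-3,5-dimethoxybenzyl]oxolan-3-yl}methanone
Product: 11 (S)-[4-(benzyloxy)-3,5-dimethoxyphenyl]{(3R,4R)-4-[4-(benzyloxy)-3,5-dimethoxybenzyl]oxolan-3-yl}methanol
Conditions: Me-CBS [1-methyl-3,3-diphenyltetrahydro-1H,3H-pyrrolo[1,2-c][1,3,2]oxazaborole, 20 mol %, antipode chosen to give the (S)-carbinol], BH3·SMe2, THF, −20 °C; MeOH quench
Reagents that add atoms: none
Why: CBS reduction with the chosen oxazaborolidine should deliver hydride to the ketone face that gives the (S)-carbinol (aryl as the large group), which is also the face preferred by the Felkin–Anh and chelation models for the adjacent ring stereocentre, so catalyst and substrate control reinforce each other.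

Step 10
Reactants: 11 (S)-[4-(benzyloxy)-3,5-dimethoxyphenyl]{(3R,4R)-4-[4-(benzyloxy)-3,5-dimethoxybenzyl]oxolan-3-yl}methanol
Product: 12 (S)-(4-hydroxy-3,5-dimethoxyphenyl)[(3R,4R)-4-(4-hydroxy-3,5-dimethoxybenzyl)oxolan-3-yl]methanol
Conditions: H2 (1 atm), 10% Pd/C, EtOAc, rt
Reagents that add atoms: none
Why: Hydrogenolysis of the two aryl benzyl ethers under neutral conditions should free both phenols before the benzylic C–OH bond is attacked, and no stereocentre is touched.

**Compound list**

1 | 4-(benzyloxy)-3,5-dimethoxybenzaldehyde | O=Cc1cc(OC)c(OCc2ccccc2)c(OC)c1 | starting material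
2 | rac-1-[4-(benzyloxy)-3,5-dimethoxyphenyl]prop-2-en-1-ol | C=CC(O)c1cc(OC)c(OCc2ccccc2)c(OC)c1 | intermediate
3 | 1-[4-(benzyloxy)-3,5-dimethoxyphenyl]prop-2-en-1-one | C=CC(=O)c1cc(OC)c(OCc2ccccc2)c(OC)c1 | intermediate
4 | rac-1-[4-(benzyloxy)-3,5-dimethoxyphenyl]-2-bromo-3-hydroxypropan-1-one | OCC(Br)C(=O)c1cc(OC)c(OCc2ccccc2)c(OC)c1 | intermediate
5 | (E)-3-[4-(benzyloxy)-3,5-dimethoxyphenyl]prop-2-enal | O=C/C=C/c1cc(OC)c(OCc2ccccc2)c(OC)c1 | intermediate
6 | 3-[4-(benzyloxy)-3,5-dimethoxyphenyl]propanal | O=CCCc1cc(OC)c(OCc2ccccc2)c(OC)c1 | intermediate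
7 | (2R)-2-[4-(benzyloxy)-3,5-dimethoxybenzyl]-4-[4-(benzyloxy)-3,5-dimethoxyphenyl]-3-(hydroxymethyl)-4-oxobutanal (C3 epimers; not isolated) | O=C[C@H](Cc1cc(OC)c(OCc2ccccc2)c(OC)c1)C(CO)C(=O)c1cc(OC)c(OCc2ccccc2)c(OC)c1 | intermediate
8 | (3R)-4-[4-(benzyloxy)-3,5-dimethoxybenzoyl]-3-[4-(benzyloxy)-3,5-dimethoxybenzyl]oxolan-2-ol (epimers at C2 and C4) | COc1cc(C[C@H]2C(O)OCC2C(=O)c2cc(OC)c(OCc3ccccc3)c(OC)c2)cc(OC)c1OCc1ccccc1 | intermediate
9 | [4-(benzyloxy)-3,5-dimethoxyphenyl]{(4R)-4-[4-(benzyloxy)-3,5-dimethoxybenzyl]oxolan-3-yl}methanone (epimers at oxolane C3) | COc1cc(C[C@H]2COCC2C(=O)c2cc(OC)c(OCc3ccccc3)c(OC)c2)cc(OC)c1OCc1ccccc1 | intermediate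
10 | [4-(benzyloxy)-3,5-dimethoxyphenyl]{(3R,4R)-4-[4-(benzyloxy)-3,5-dimethoxybenzyl]oxolan-3-yl}methanone | COc1cc(C[C@H]2COC[C@@H]2C(=O)c2cc(OC)c(OCc3ccccc3)c(OC)c2)cc(OC)c1OCc1ccccc1 | intermediate
11 | (S)-[4-(benzyloxy)-3,5-dimethoxyphenyl]{(3R,4R)-4-[4-(benzyloxy)-3,5-dimethoxybenzyl]oxolan-3-yl}methanol | COc1cc(C[C@H]2COC[C@@H]2[C@H](O)c2cc(OC)c(OCc3ccccc3)c(OC)c2)cc(OC)c1OCc1ccccc1 | intermediate
12 | (S)-(4-hydroxy-3,5-dimethoxyphenyl)[(3R,4R)-4-(4-hydroxy-3,5-dimethoxybenzyl)oxolan-3-yl]methanol | COc1cc(C[C@H]2COC[C@@H]2[C@H](O)c2cc(OC)c(O)c(OC)c2)cc(OC)c1O | target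

**Step count.** Total: 10 steps. Longest linear sequence: 8 steps (steps 1, 2, 3, 6, 7, 8, 9, 10).

**Steps most likely to fail**

Step 6. The hindered secondary α-acyl radical may be reduced by hydrogen-atom capture, or 4 may lose HBr, faster than the radical adds to the enamine, and enantiocontrol may erode. The fallback is a two-electron pathway that still makes the same two ring bonds in one operation. Starting from 6, an enamine-catalysed Michael addition to (E)-3-nitroprop-2-en-1-ol (OC/C=C/[N+](=O)[O-]) with (S)-α,α-diphenylprolinol trimethylsilyl ether and benzoic acid in toluene at 0 °C, followed in the same flask by hemiacetalisation, should give the nitro lactol (3R)-3-[4-(benzyloxy)-3,5-dimethoxybenzyl]-4-(nitromethyl)oxolan-2-ol F1. Et3SiH with BF3·OEt2 should then give the nitromethyl oxolane F2. A reductive Nef reaction (NaOMe, MeOH; then buffered aqueous TiCl3) should give the oxolane-3-carbaldehyde F3. Addition of [4-(benzyloxy)-3,5-dimethoxyphenyl]magnesium bromide (from the aryl bromide and Mg) should give the carbinol mixture F4, and Dess–Martin oxidation of F4 comes back to the route at 9, which enters step 8.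

Step 3. Electrophilic bromination of the electron-rich aryl ring, or dibromination, may compete with the slow bromonium formation on the electron-poor alkene. The fallback builds the bromohydrin by another order of events. Starting from 2, hydroboration–oxidation (9-BBN, THF; NaOH, H2O2) should give 1-[4-(benzyloxy)-3,5-dimethoxyphenyl]propane-1,3-diol F5. Benzylic-selective oxidation with MnO2 in CH2Cl2 should give the β-hydroxy ketone 1-[4-(benzyloxy)-3,5-dimethoxyphenyl]-3-hydroxypropan-1-one F6, and α-bromination of the ketone with PhNMe3Br3 in THF at 0 °C comes back to the route at 4.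

Step 10. Once a phenol is freed, over-reduction by hydrogenolysis of the electron-rich benzylic C–OH bond may set in. The fallback reverses the order of the last two operations. Starting from 10, hydrogenolysis (H2, 10% Pd/C, EtOAc) at the ketone stage should give the bis-phenol ketone (4-hydroxy-3,5-dimethoxyphenyl)[(3R,4R)-4-(4-hydroxy-3,5-dimethoxybenzyl)oxolan-3-yl]methanone F7. CBS reduction with Me-CBS of the required handedness and excess BH3·SMe2 (the phenols being carried as aryloxyboranes until the methanol quench) then comes back to the route at 12.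

Further compounds
F1 | step 6 | (3R)-3-[4-(benzyloxy)-3,5-dimethoxybenzyl]-4-(nitromethyl)oxolan-2-ol (epimers at C2 and C4) | COc1cc(C[C@H]2C(O)OCC2C[N+](=O)[O-])cc(OC)c1OCc1ccccc1
F2 | step 6 | (3R)-3-[4-(benzyloxy)-3,5-dimethoxybenzyl]-4-(nitromethyl)oxolane (epimers at C4) | COc1cc(C[C@H]2COCC2C[N+](=O)[O-])cc(OC)c1OCc1ccccc1
F3 | step 6 | (4R)-4-[4-(benzyloxy)-3,5-dimethoxybenzyl]oxolane-3-carbaldehyde (epimers at C3) | COc1cc(C[C@H]2COCC2C=O)cc(OC)c1OCc1ccccc1
F4 | step 6 | [4-(benzyloxy)-3,5-dimethoxyphenyl]{(4R)-4-[4-(benzyloxy)-3,5-dimethoxybenzyl]oxolan-3-yl}methanol (epimer mixture) | COc1cc(C[C@H]2COCC2C(O)c2cc(OC)c(OCc3ccccc3)c(OC)c2)cc(OC)c1OCc1ccccc1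
F5 | step 3 | 1-[4-(benzyloxy)-3,5-dimethoxyphenyl]propane-1,3-diol | OCCC(O)c1cc(OC)c(OCc2ccccc2)c(OC)c1
F6 | step 3 | 1-[4-(benzyloxy)-3,5-dimethoxyphenyl]-3-hydroxypropan-1-one | OCCC(=O)c1cc(OC)c(OCc2ccccc2)c(OC)c1
F7 | step 10 | (4-hydroxy-3,5-dimethoxyphenyl)[(3R,4R)-4-(4-hydroxy-3,5-dimethoxybenzyl)oxolan-3-yl]methanone | COc1cc(C[C@H]2COC[C@@H]2C(=O)c2cc(OC)c(O)c(OC)c2)cc(OC)c1O
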